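**Retrosynthetic overview**

1. Feature: in the cyclohex-2-enone ring (C1 ketone, C2 methyl-bearing alkene carbon, C3 alkene carbon with the 2-oxopentyl chain, C4 CH2, C5 carbinol, C6 with methyl and the orsellinate oxygen), C2=C3 with both substituents is an internal alkyne lodged between C1 and C4. The remaining atoms form a cyclobutanone C1–C6–C5–C4 that already holds both stereocentres (5S,6R; ester oxygen trans to O5).
2. Last ring: C1–C2 and C3–C4 are made by nickel-catalysed insertion of 2-(but-2-yn-1-yl)-2-propyl-1,3-dioxolane into the C1–C4 bond of that cyclobutanone.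
3. First ring: C1–C4 and C5–C6 come from a [2+2] of an aroyloxy(methyl)ketene with a vinyl ether whose oxygen carries a chiral, acid-labile 1-arylethyl group. The hindered tertiary ester is therefore made earlier as a secondary ester, by carboxylate alkylation.
4. Alkyne: a butanal-derived dithiane anion is alkylated with 1-bromobut-2-yne, then the thioketal is exchanged for the dioxolane.
5. Ring order: four-membered ring (step 6), two-carbon expansion to the six-membered ring (step 10), one acid treatment to unmask everything (step 11).

Key step: step 10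

Remark: the (S)-configured auxiliary is assumed to shield the vinyl ether face that would lead to 3R (s-trans enol ether, carbinol hydrogen in the olefin plane, aryl group over one face); should the opposite sense be found, the equally available (R)-alcohol is used and nothing else changes.

**Route**

Step 1
Reactants: 1 orsellinic acid (2,4-dihydroxy-6-methylbenzoic acid); 2 benzyl 2-bromopropanoate (racemic)
Product: 3 1-(benzyloxy)-1-oxopropan-2-yl 2,4-dihydroxy-6-methylbenzoate (racemic)
Conditions: KHCO3 (1.1 equiv), DMF, rt
Reagents that add atoms: none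
Why: SN2 O-alkylation of a carboxylate by an α-bromo ester; hydrogencarbonate ionises only the carboxylic acid and not the phenols, so the hindered acid is esterified through its own oxygen, and the new centre may stay racemic because it becomes the sp2 carbon of the ketene.

Step 2
Reactants: 3 racemic benzyl O-orsellinoyl-lactate
Product: 4 1-(benzyloxy)-1-oxopropan-2-yl 2,4-bis(methoxymethoxy)-6-methylbenzoate (racemic)
Conditions: MOMCl, iPr2NEt, Bu4NI (cat.), CH2Cl2, 0 °C to reflux
Reagents that add atoms: chloromethyl methyl ether, COCCl
Why: Williamson-type acetal formation on both phenols; excess reagent, iodide catalysis and warming should also cap the hydrogen-bonded ortho phenol, and the amine base is too weak to enolise the α-acyloxy ester.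

Step 3
Reactants: 4 racemic benzyl O-[bis(methoxymethyl)orsellinoyl]lactate
Product: 5 2-{[2,4-bis(methoxymethoxy)-6-methylbenzoyl]oxy}propanoic acid (racemic)
Conditions: H2 (1 atm), 10% Pd/C, EtOAc, rt
Reagents that add atoms: none
Why: Hydrogenolysis of the benzyl ester under neutral conditions, which should leave the aryl ester and the MOM acetals untouched.

Step 4
Reactants: 5 racemic O-[bis(methoxymethyl)orsellinoyl]lactic acid
Product: 6 1-chloro-1-oxopropan-2-yl 2,4-bis(methoxymethoxy)-6-methylbenzoate (racemic acid chloride, used crude)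
Conditions: 1-chloro-N,N,2-trimethylprop-1-en-1-amine, CH2Cl2, 0 °C to rt
Reagents that add atoms: 1-chloro-N,N,2-trimethylprop-1-en-1-amine, CC(C)=C(Cl)N(C)C
Why: Acid chloride formation with an α-chloroenamine proceeds without free HCl, so the acid-sensitive MOM acetals should survive.

Step 5
Reactants: 7 (S)-1-(2,4,6-triisopropylphenyl)ethanol; 8 vinyl acetate
Product: 9 2-[(1S)-1-(ethenyloxy)ethyl]-1,3,5-triisopropylbenzene
Conditions: [Ir(cod)Cl]2 (2 mol%), Na2CO3 (0.6 equiv), toluene, 100 °C
Reagents that add atoms: none
Why: Iridium-catalysed transfer vinylation of an alcohol with vinyl acetate; only the O–H bond is exchanged, so the (S) carbinol centre is not touched, and carbonate takes up the acetic acid.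

Step 6
Reactants: 6 racemic O-[bis(methoxymethyl)orsellinoyl]lactoyl chloride; 9 (S)-configured arylethyl vinyl ether
Product: 11 (2R,3S)-2-methyl-2-[2,4-bis(methoxymethoxy)-6-methylbenzoyloxy]-3-[(1S)-1-(2,4,6-triisopropylphenyl)ethoxy]cyclobutan-1-one, via aroyloxy(methyl)ketene 10 (not isolated)
Conditions: Et3N (1.5 equiv), toluene, 60 °C, slow addition of 6 (1.5 equiv) to 9
Reagents that add atoms: none
Why: Dehydrochlorination gives the ketene, which should undergo thermal ketene–enol ether [2+2] cycloaddition: the nucleophilic CH2 terminus bonds to the ketene carbonyl carbon (3-alkoxy regiochemistry); the contra-steric rule of ketene cycloadditions places the effectively larger methyl group cis to the alkoxy group and hence the oxygen-linked ester trans to it; the aryl group of the auxiliary shields one face of the vinyl ether as in chiral enol ether–ketene cycloadditions, setting 3S and with it 2R; and because the auxiliary is stereogenic any minor isomers are diastereomers removable by chromatography.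

Step 7
Reactants: 12 butanal
Product: 13 2-propyl-1,3-dithiane
Conditions: propane-1,3-dithiol, BF3·OEt2 (cat.), CH2Cl2, 0 °C to rt
Reagents that add atoms: propane-1,3-dithiol, SCCCS
Why: Lewis acid-catalysed thioacetalisation of an aldehyde, a standard entry to an acyl anion equivalent.

Step 8
Reactants: 13 propyl dithiane; 14 1-bromobut-2-yne
Product: 16 2-(but-2-yn-1-yl)-2-propyl-1,3-dithiane, via 2-lithio-2-propyl-1,3-dithiane 15 (not isolated)
Conditions: n-BuLi, THF, −30 °C; then 14, −78 °C to rt
Reagents that add atoms: none
Why: Corey–Seebach umpolung alkylation of the lithiated dithiane with a primary propargylic bromide (SN2), which places exactly one CH2 between the masked carbonyl and the alkyne (alkylating a β-keto ester enolate with the same bromide would give the homologue with two).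

Step 9
Reactants: 16 butynyl propyl dithiane
Product: 17 2-(but-2-yn-1-yl)-2-propyl-1,3-dioxolane
Conditions: PhI(OCOCF3)2, ethane-1,2-diol, MeCN, rt
Reagents that add atoms: ethane-1,2-diol, OCCO
Why: Oxidative dethioacetalisation with a hypervalent iodine reagent in the presence of the diol, which captures the activated thionium species as the dioxolane, so the isomerisation-prone β,γ-alkynyl ketone is never set free and the alkyne is left alone.

Step 10
Reactants: 11 aroyloxy cyclobutanone; 17 butynyl propyl dioxolane
Product: 18 (1R,6S)-1,3-dimethyl-2-oxo-4-[(2-propyl-1,3-dioxolan-2-yl)methyl]-6-[(1S)-1-(2,4,6-triisopropylphenyl)ethoxy]cyclohex-3-en-1-yl 2,4-bis(methoxymethoxy)-6-methylbenzoate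
Conditions: Ni(cod)2 (10 mol%), PCy3 (20 mol%), toluene, 100 °C, alkyne in excess (2.5 equiv)
Reagents that add atoms: none
Why: Zerovalent nickel joins the C1 carbonyl of 11 and the alkyne by oxidative cyclisation to a spiro oxanickelacyclopentene (C1–C2 bond), β-carbon elimination then opens the strained C1–C4 bond to a seven-membered nickelacycle, and C(sp2)–C(sp3) reductive elimination forms C3–C4. The closest known reaction is the nickel-catalysed intermolecular insertion of internal alkynes into cyclobutanones, a formal [4+2] that gives cyclohex-2-enones. The six-membered ring is closed by that reductive elimination from the seven-membered metallacycle, that is, a two-carbon ring expansion driven by release of four-ring strain. No stereocentre is formed; C6 is never bonded to nickel and C5 is only β to it, so both should pass through unchanged. Two selectivities are needed: the carbonyl carbon must bond to the methyl-bearing alkyne carbon, which should follow from the size difference between methyl and the neopentyl-like ketal arm (whose oxygen can also chelate nickel in a five-membered ring once nickel sits on C3), and ring opening must break C1–C4 and not C1–C6, which the quaternary ester-bearing C6 should ensure because its migration would put nickel on a fully substituted carbon. The C5 oxygen is carried as a bulky alkyl ether, a poor leaving group, so that reductive elimination should outrun β-oxygen elimination from the C4–nickel bond.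

Step 11
Reactants: 18 fully protected cyclohexenone
Product: 19 talarophilone, (1R,6S)-6-hydroxy-1,3-dimethyl-2-oxo-4-(2-oxopentyl)cyclohex-3-en-1-yl 2,4-dihydroxy-6-methylbenzoate
Conditions: TFA–H2O (9:1), CH2Cl2, 0 °C
Reagents that add atoms: water, O
Why: Acid-catalysed solvolysis should cleave the two phenolic MOM acetals, the ionisable benzylic 1-arylethyl ether and the dioxolane in one operation, with water trapping the cations; no bond to C5 or C6 is broken, and low temperature and short exposure are meant to forestall aroyl shift to O5 and loss of water across C4–C5.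

**Compound list**

1 | orsellinic acid | Cc1cc(O)cc(O)c1C(=O)O | starting material
2 | benzyl 2-bromopropanoate (racemic) | CC(Br)C(=O)OCc1ccccc1 | starting material
3 | 1-(benzyloxy)-1-oxopropan-2-yl 2,4-dihydroxy-6-methylbenzoate (racemic) | Cc1cc(O)cc(O)c1C(=O)OC(C)C(=O)OCc1ccccc1 | intermediate
4 | 1-(benzyloxy)-1-oxopropan-2-yl 2,4-bis(methoxymethoxy)-6-methylbenzoate (racemic) | Cc1cc(OCOC)cc(OCOC)c1C(=O)OC(C)C(=O)OCc1ccccc1 | intermediate
5 | 2-{[2,4-bis(methoxymethoxy)-6-methylbenzoyl]oxy}propanoic acid (racemic) | Cc1cc(OCOC)cc(OCOC)c1C(=O)OC(C)C(=O)O | intermediate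
6 | 1-chloro-1-oxopropan-2-yl 2,4-bis(methoxymethoxy)-6-methylbenzoate (racemic) | Cc1cc(OCOC)cc(OCOC)c1C(=O)OC(C)C(Cl)=O | intermediate
7 | (S)-1-(2,4,6-triisopropylphenyl)ethanol | C[C@H](O)c1c(C(C)C)cc(C(C)C)cc1C(C)C | starting material
8 | vinyl acetate | C=COC(C)=O | starting material
9 | 2-[(1S)-1-(ethenyloxy)ethyl]-1,3,5-triisopropylbenzene | C=CO[C@@H](C)c1c(C(C)C)cc(C(C)C)cc1C(C)C | intermediate
10 | 1-oxoprop-1-en-2-yl 2,4-bis(methoxymethoxy)-6-methylbenzoate, the aroyloxy(methyl)ketene | CC(=C=O)OC(=O)c1c(C)cc(OCOC)cc1OCOC | intermediate (not isolated)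
11 | (2R,3S)-2-methyl-2-[2,4-bis(methoxymethoxy)-6-methylbenzoyloxy]-3-[(1S)-1-(2,4,6-triisopropylphenyl)ethoxy]cyclobutan-1-one | O=C1[C@](C)(OC(=O)c2c(C)cc(OCOC)cc2OCOC)[C@@H](O[C@@H](C)c2c(C(C)C)cc(C(C)C)cc2C(C)C)C1 | intermediate
12 | butanal | CCCC=O | starting material
13 | 2-propyl-1,3-dithiane | CCCC1SCCCS1 | intermediate
14 | 1-bromobut-2-yne | CC#CCBr | starting material
15 | 2-lithio-2-propyl-1,3-dithiane | [Li]C1(CCC)SCCCS1 | intermediate (not isolated)
16 | 2-(but-2-yn-1-yl)-2-propyl-1,3-dithiane | CC#CCC1(CCC)SCCCS1 | intermediate
17 | 2-(but-2-yn-1-yl)-2-propyl-1,3-dioxolane | CC#CCC1(CCC)OCCO1 | intermediate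
18 | (1R,6S)-1,3-dimethyl-2-oxo-4-[(2-propyl-1,3-dioxolan-2-yl)methyl]-6-[(1S)-1-(2,4,6-triisopropylphenyl)ethoxy]cyclohex-3-en-1-yl 2,4-bis(methoxymethoxy)-6-methylbenzoate | CCCC1(CC2=C(C)C(=O)[C@](C)(OC(=O)c3c(C)cc(OCOC)cc3OCOC)[C@@H](O[C@@H](C)c3c(C(C)C)cc(C(C)C)cc3C(C)C)C2)OCCO1 | intermediate
19 | talarophilone | CCCC(=O)CC1=C(C)C(=O)[C@](C)(OC(=O)c2c(C)cc(O)cc2O)[C@@H](O)C1 | target

**Step count**

Total: 11 steps. Longest linear sequence: 7 steps (1, 2, 3, 4, 6, 10, 11).

**Steps most likely to fail**

Step 10. Oxidative cyclisation at the hindered, doubly α-substituted carbonyl may be slower than nickel-mediated oligomerisation of the alkyne. The alkyne may also insert in the opposite orientation, since methyl and a CH2-linked arm differ only moderately in size. After ring opening, β-oxygen elimination from the C4–nickel bond or cleavage of C1–C6 may compete, and zerovalent nickel may attack the α-acyloxy C–O bond instead of the carbonyl. The fallback sets out from 16 and 11 and comes back at 19. It replaces the dialkyl alkyne by a conjugated enyne: an alkene next to the alkyne is known to hold nickel on the adjacent alkyne carbon in nickel-mediated alkyne–carbonyl couplings, and an enyne is the better π-acceptor. Dithiane 16 is unmasked with PhI(OCOCF3)2 in aqueous MeCN buffered with NaHCO3 to oct-6-yn-4-one F1. Deprotonation at the more acidic propargylic CH2 with LiN(SiMe3)2 at −78 °C and O-silylation with TBSOTf should give the silyl dienol ether (Z)-tert-butyl(dimethyl)(oct-4-en-6-yn-4-yloxy)silane F2; either alkene geometry would serve. F2 and 11 under Ni(cod)2/PCy3 in toluene should give (1R,6S)-4-[(1Z)-2-(tert-butyldimethylsilyloxy)pent-1-en-1-yl]-1,3-dimethyl-2-oxo-6-[(1S)-1-(2,4,6-triisopropylphenyl)ethoxy]cyclohex-3-en-1-yl 2,4-bis(methoxymethoxy)-6-methylbenzoate F3, with the methyl-bearing alkyne carbon bonded to C1. The acid treatment of step 11 then hydrolyses the silyl enol ether to the side-chain ketone together with the MOM and arylethyl ethers and delivers 19.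

Step 6. The ketene may react too slowly with the hindered vinyl ether and be lost to dimerisation or simple acylation. The ketene substituents may be placed with poor cis/trans control relative to the ether, or the auxiliary may give poor facial selectivity. The fallback sets out from 6 and comes back at 19. It gives up auxiliary control for an unhindered achiral ketenophile used in large excess, followed by resolution. Acid chloride 6 and Et3N with tert-butyl vinyl ether as co-solvent should give racemic (2R,3S)-3-tert-butoxy-2-methyl-2-[2,4-bis(methoxymethoxy)-6-methylbenzoyloxy]cyclobutan-1-one F4. Preparative chromatography on a chiral stationary phase separates (2R,3S)-3-tert-butoxy-2-methyl-2-[2,4-bis(methoxymethoxy)-6-methylbenzoyloxy]cyclobutan-1-one F5, whose configuration is to be assigned by crystallography. Insertion of 17 as in step 10 should give (1R,6S)-6-tert-butoxy-1,3-dimethyl-2-oxo-4-[(2-propyl-1,3-dioxolan-2-yl)methyl]cyclohex-3-en-1-yl 2,4-bis(methoxymethoxy)-6-methylbenzoate F6. Aqueous TFA as in step 11 cleaves the tert-butyl ether with the MOM groups and the dioxolane and gives 19.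

Step 11. The dioxolane may need longer aqueous acid than the freed product tolerates. In that time the aroyl group may shift from the tertiary oxygen to the freed O5, water may be lost across C4–C5, or the benzylic cation may alkylate the freed resorcinol ring. The fallback sets out from 18 and comes back at 19. It splits the single hydrolysis into two orthogonal operations. I2 (10 mol%) in acetone at rt exchanges the dioxolane onto the solvent under neutral conditions and should give (1R,6S)-1,3-dimethyl-2-oxo-4-(2-oxopentyl)-6-[(1S)-1-(2,4,6-triisopropylphenyl)ethoxy]cyclohex-3-en-1-yl 2,4-bis(methoxymethoxy)-6-methylbenzoate F7, with phenol and O5 protection still in place. A short treatment with TFA in CH2Cl2 at 0 °C, with a few equivalents of water as cation trap, then removes the two MOM groups and the arylethyl ether and gives 19.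

**Further compounds**

F1 | step 10 | oct-6-yn-4-one | CCCC(=O)CC#CC
F2 | step 10 | (Z)-tert-butyl(dimethyl)(oct-4-en-6-yn-4-yloxy)silane | CCC/C(O[Si](C)(C)C(C)(C)C)=C/C#CC
F3 | step 10 | (1R,6S)-4-[(1Z)-2-(tert-butyldimethylsilyloxy)pent-1-en-1-yl]-1,3-dimethyl-2-oxo-6-[(1S)-1-(2,4,6-triisopropylphenyl)ethoxy]cyclohex-3-en-1-yl 2,4-bis(methoxymethoxy)-6-methylbenzoate | CCC/C(O[Si](C)(C)C(C)(C)C)=C/C1=C(C)C(=O)[C@](C)(OC(=O)c2c(C)cc(OCOC)cc2OCOC)[C@@H](O[C@@H](C)c2c(C(C)C)cc(C(C)C)cc2C(C)C)C1
F4 | step 6 | racemic (2R,3S)-3-tert-butoxy-2-methyl-2-[2,4-bis(methoxymethoxy)-6-methylbenzoyloxy]cyclobutan-1-one | O=C1[C@](C)(OC(=O)c2c(C)cc(OCOC)cc2OCOC)[C@@H](OC(C)(C)C)C1.O=C1[C@@](C)(OC(=O)c2c(C)cc(OCOC)cc2OCOC)[C@H](OC(C)(C)C)C1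
F5 | step 6 | (2R,3S)-3-tert-butoxy-2-methyl-2-[2,4-bis(methoxymethoxy)-6-methylbenzoyloxy]cyclobutan-1-one | O=C1[C@](C)(OC(=O)c2c(C)cc(OCOC)cc2OCOC)[C@@H](OC(C)(C)C)C1
F6 | step 6 | (1R,6S)-6-tert-butoxy-1,3-dimethyl-2-oxo-4-[(2-propyl-1,3-dioxolan-2-yl)methyl]cyclohex-3-en-1-yl 2,4-bis(methoxymethoxy)-6-methylbenzoate | CCCC1(CC2=C(C)C(=O)[C@](C)(OC(=O)c3c(C)cc(OCOC)cc3OCOC)[C@@H](OC(C)(C)C)C2)OCCO1
F7 | step 11 | (1R,6S)-1,3-dimethyl-2-oxo-4-(2-oxopentyl)-6-[(1S)-1-(2,4,6-triisopropylphenyl)ethoxy]cyclohex-3-en-1-yl 2,4-bis(methoxymethoxy)-6-methylbenzoate | CCCC(=O)CC1=C(C)C(=O)[C@](C)(OC(=O)c2c(C)cc(OCOC)cc2OCOC)[C@@H](O[C@@H](C)c2c(C(C)C)cc(C(C)C)cc2C(C)C)C1
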